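**Retrosynthetic overview**
- Last bond: C2'–C3' of the lower trienamide, by Heck coupling of a 4-vinyl epoxyquinol enamide with the (2E,4E)-5-iodopentadienamide of the aminocyclopentenone unit.
- Key bond: the enamide C2–N bond, by blue-light nickel/photoredox coupling of the core enol triflate with the (6R)-dienamide.
- Core from (−)-quinic acid: derived enone → vinyl addition sets the tertiary carbinol → hydroxyl-directed epoxidation → diol to diosphenol → triflate.
- Upper amide from (S)-3-bromo-2-methylpropan-1-ol (Kochi coupling, oxidation/Wittig, HWE); lower amide from ethyl (2E)-4-oxobut-2-enoate (Takai, hydrolysis, amidation).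
- Ring order: the carbocycle is bought; a lactone and a dioxolane are formed first and later removed; the oxirane is the only ring built and kept; the cyclopentenone ring is bought.

Assumption: 2-amino-3-hydroxycyclopent-2-en-1-one hydrochloride, (S)-3-bromo-2-methylpropan-1-ol and ethyl (2E)-4-oxobut-2-enoate are taken as purchasable catalogue compounds.

**Route**

Step 1
Reactants: 1 (−)-quinic acid [(1S,3R,4S,5R)-1,3,4,5-tetrahydroxycyclohexane-1-carboxylic acid]
Product: 2 quinide acetonide (carboxyl lactonised onto the 3-OH; cis-4,5-diol as isopropylidene ketal; tertiary 1-OH free)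
Conditions: Me2C(OMe)2, TsOH·H2O (cat.), acetone, reflux
Reagents that add atoms: 2,2-dimethoxypropane, COC(C)(C)OC
Why: Acid-catalysed transketalisation protects the only cis-vicinal diol while the carboxyl group lactonises onto the cis-disposed 3-OH, a standard protection of quinic acid that touches no stereocenter.

Step 2
Reactants: 2 quinide acetonide
Product: 4 (3R,4S,5R)-3-hydroxy-4,5-(isopropylidenedioxy)cyclohexan-1-one, via reduced triol 3 (not isolated)
Conditions: NaBH4, EtOH, 0 → 23 °C; AcOH to pH 6; then NaIO4, H2O, 0 → 23 °C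
Reagents that add atoms: none
Why: Borohydride reduction of the lactone gives a tertiary-carbinol/CH2OH 1,2-diol that periodate cleaves (Malaprade glycol cleavage) to the ring ketone, leaving the three remaining ring stereocenters untouched.

Step 3
Reactants: 4 (3R,4S,5R)-3-hydroxy-4,5-(isopropylidenedioxy)cyclohexan-1-one
Product: 6 (4S,5R)-4,5-(isopropylidenedioxy)cyclohex-2-en-1-one, via mesylate 5 (not isolated)
Conditions: MsCl, Et3N, CH2Cl2, 0 → 23 °C
Reagents that add atoms: none
Why: Mesylation of the β-hydroxyl and E1cB elimination give the conjugated enone, removing only the C3 stereocenter and keeping the two acetonide carbons.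

Step 4
Reactants: 6 (4S,5R)-4,5-(isopropylidenedioxy)cyclohex-2-en-1-one
Product: 7 (1R,4S,5R)-4,5-(isopropylidenedioxy)-1-vinylcyclohex-2-en-1-ol (1-OH cis to the dioxolane oxygens)
Conditions: CH2=CHMgBr, CeCl3, THF, −78 °C
Reagents that add atoms: vinylmagnesium bromide, C=C[Mg]Br
Why: Organocerium 1,2-addition (Imamoto conditions suppress enolisation and β-alkoxide elimination) takes place on the convex face anti to the cis-fused dioxolane, so the new tertiary carbinol (1R, the later C4) is set by the quinic-acid-derived C4/C5 centers.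

Step 5
Reactants: 7 (1R,4S,5R)-4,5-(isopropylidenedioxy)-1-vinylcyclohex-2-en-1-ol
Product: 8 (1R,2R,3R,4R,5R)-2,3-epoxy-4,5-(isopropylidenedioxy)-1-vinylcyclohexan-1-ol (oxirane oxygen, 1-OH and dioxolane on one face)
Conditions: VO(acac)2 (5 mol %), t-BuOOH (1.2 equiv), CH2Cl2, 0 → 23 °C
Reagents that add atoms: tert-butyl hydroperoxide, CC(C)(C)OO
Why: In this hydroxyl-directed vanadium-catalysed epoxidation the vanadium alkoxide of the tertiary allylic alcohol delivers oxygen to the ring cis-alkene syn to that OH, setting both oxirane carbons from C1, and the 1,2-disubstituted ring alkene reacts well before the monosubstituted vinyl group.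

Step 6
Reactants: 8 (1R,2R,3R,4R,5R)-2,3-epoxy-4,5-(isopropylidenedioxy)-1-vinylcyclohexan-1-ol
Product: 9 (1R,2R,3R,4R,5R)-2,3-epoxy-1-vinylcyclohexane-1,4,5-triol
Conditions: AcOH/H2O (4:1), 40 °C
Reagents that add atoms: none
Why: Mild acetal hydrolysis frees the cis-diol while the oxirane survives, because it is flanked by oxygenated carbons and every neighbouring hydroxyl sits on its own face so that no backside opening is possible.

Step 7
Reactants: 9 (1R,2R,3R,4R,5R)-2,3-epoxy-1-vinylcyclohexane-1,4,5-triol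
Product: 10 (4S,5R,6S)-5,6-epoxy-2,4-dihydroxy-4-vinylcyclohex-2-en-1-one (diosphenol form of the 1,2-dione; 4-OH syn to the oxirane)
Conditions: IBX (3 equiv), DMSO, 23 °C
Reagents that add atoms: none
Why: IBX oxidises vicinal diols to α-diketones without C–C cleavage and cannot oxidise the tertiary alcohol, and the dione enolises only toward the CH2 group, which removes the two acetonide-derived stereocenters and leaves the carbinol and oxirane centers intact.

Step 8
Reactants: 10 (4S,5R,6S)-5,6-epoxy-2,4-dihydroxy-4-vinylcyclohex-2-en-1-one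
Product: 11 (4S,5R,6S)-5,6-epoxy-4-hydroxy-1-oxo-4-vinylcyclohex-2-en-2-yl trifluoromethanesulfonate
Conditions: PhNTf2, Et3N, DMAP (cat.), CH2Cl2, −20 → 0 °C
Reagents that add atoms: N-phenylbis(trifluoromethanesulfonimide), O=S(=O)(N(c1ccccc1)S(=O)(=O)C(F)(F)F)C(F)(F)F
Why: In this enol triflation the acidic diosphenol hydroxyl is sulfonylated by the mild triflimide reagent, whereas the hindered tertiary alcohol does not react.

Step 9
Reactants: 12 (S)-3-bromo-2-methylpropan-1-ol
Product: 13 (R)-2-methylhexan-1-ol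
Conditions: n-PrMgCl (3 equiv), Li2CuCl4 (3 mol %), THF, −20 → 0 °C
Reagents that add atoms: propylmagnesium chloride, CCC[Mg]Cl
Why: Kochi copper-catalysed sp3–sp3 coupling of the primary bromide (the first equivalent of Grignard reagent only deprotonates the hydroxyl) extends the chain without touching the bought stereocenter, which becomes the 6R center of the side chain.

Step 10
Reactants: 13 (R)-2-methylhexan-1-ol
Product: 15 (2E,4R)-2,4-dimethyloct-2-enal, via (R)-2-methylhexanal 14 (not isolated)
Conditions: TEMPO (10 mol %), PhI(OAc)2, ClCH2CH2Cl, 23 °C; then Ph3P=C(Me)CHO, 80 °C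
Reagents that add atoms: 2-(triphenylphosphoranylidene)propanal, CC(C=O)=P(c1ccccc1)(c1ccccc1)c1ccccc1
Why: The TEMPO/PhI(OAc)2 oxidation gives the epimerisable α-branched aldehyde, which is trapped in the same pot by Wittig reaction with the stabilised, non-basic formyl ylide to give the (E)-enal with the stereocenter intact.

Step 11
Reactants: 15 (2E,4R)-2,4-dimethyloct-2-enal
Product: 16 (2E,4E,6R)-4,6-dimethyldeca-2,4-dienamide
Conditions: (EtO)2P(O)CH2CONH2, NaH, THF, 0 → 23 °C
Reagents that add atoms: diethyl (2-amino-2-oxoethyl)phosphonate, CCOP(=O)(CC(N)=O)OCC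
Why: Horner–Wadsworth–Emmons olefination with the carbamoylmethyl phosphonate gives the (E)-configured primary dienamide directly.

Step 12
Reactants: 11 (4S,5R,6S)-5,6-epoxy-4-hydroxy-1-oxo-4-vinylcyclohex-2-en-2-yl trifluoromethanesulfonate; 16 (2E,4E,6R)-4,6-dimethyldeca-2,4-dienamide
Product: 17 (2E,4E,6R)-N-[(4S,5R,6S)-5,6-epoxy-4-hydroxy-1-oxo-4-vinylcyclohex-2-en-2-yl]-4,6-dimethyldeca-2,4-dienamide
Conditions: NiBr2(dme) (10 mol %), dtbbpy (12 mol %), [Ir(ppy)2(dtbbpy)]PF6 (2 mol %), K3PO4, MeCN, 450 nm LEDs, 25 °C, degassed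
Reagents that add atoms: none
Why: Proposed new method: zerovalent nickel formed by photoreduction should insert readily into the electron-poor C(sp2)–OTf bond of the α-triflyloxy enone, the primary amide is deprotonated on divalent nickel by K3PO4, and the photoexcited iridium complex (triplet energy too low to isomerise the diene) oxidises this vinyl nickel amidate to trivalent nickel, which forms the enamide C–N bond by reductive elimination at 25 °C without touching any stereocenter, the closest known reaction types being nickel/photoredox N-arylation of amides and sulfonamides with aryl halides and thermal palladium-catalysed amidation of enol triflates.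

Step 13
Reactants: 18 ethyl (2E)-4-oxobut-2-enoate
Product: 19 ethyl (2E,4E)-5-iodopenta-2,4-dienoate
Conditions: CrCl2 (6 equiv), CHI3, THF, 0 °C
Reagents that add atoms: iodoform, IC(I)I
Why: In the Takai olefination the geminal dichromium species from iodoform adds to the aldehyde and eliminates to the (E)-vinyl iodide, leaving the ester untouched.

Step 14
Reactants: 19 ethyl (2E,4E)-5-iodopenta-2,4-dienoate
Product: 20 (2E,4E)-5-iodopenta-2,4-dienoic acid
Conditions: LiOH, THF/H2O, 0 → 23 °C; then 1 M HCl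
Reagents that add atoms: lithium hydroxide, [Li+].[OH-]
Why: Mild saponification of the ethyl ester leaves the vinyl iodide and the diene geometry unchanged.

Step 15
Reactants: 20 (2E,4E)-5-iodopenta-2,4-dienoic acid; 21 2-amino-3-hydroxycyclopent-2-en-1-one hydrochloride
Product: 23 (2E,4E)-N-(2-hydroxy-5-oxocyclopent-1-en-1-yl)-5-iodopenta-2,4-dienamide, via acid chloride 22 (not isolated)
Conditions: (COCl)2, DMF (cat.), CH2Cl2, 0 → 23 °C; then 21, Et3N, CH2Cl2, 0 → 23 °C
Reagents that add atoms: none
Why: The acid chloride acylates the amino enol under Schotten–Baumann-type conditions, and any O-acylated material undergoes O→N acyl migration in the presence of Et3N to give the N-acyl vinylogous acid.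

Step 16
Reactants: 17 (2E,4E,6R)-N-[(4S,5R,6S)-5,6-epoxy-4-hydroxy-1-oxo-4-vinylcyclohex-2-en-2-yl]-4,6-dimethyldeca-2,4-dienamide; 23 (2E,4E)-N-(2-hydroxy-5-oxocyclopent-1-en-1-yl)-5-iodopenta-2,4-dienamide
Product: 24 target, (2E,4E,6R)-N-[(4S,5R,6S)-5,6-epoxy-4-hydroxy-4-[(1E,3E,5E)-7-[(2-hydroxy-5-oxocyclopent-1-en-1-yl)amino]-7-oxohepta-1,3,5-trienyl]-1-oxocyclohex-2-en-2-yl]-4,6-dimethyldeca-2,4-dienamide
Conditions: Pd(OAc)2 (10 mol %), Bu4NCl, NaHCO3, DMF, 35 °C, dark
Reagents that add atoms: none
Why: In this Jeffery-type Heck reaction the dienylpalladium species adds to the terminal carbon of the vinyl carbinol and, because the carbinol carbon bears no hydrogen, syn β-hydride elimination can only give the (E)-alkene, completing the (E,E,E)-triene without touching any stereocenter.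

**Compound list**

1 | (−)-quinic acid, (1S,3R,4S,5R)-1,3,4,5-tetrahydroxycyclohexane-1-carboxylic acid | O[C@]1(C(=O)O)C[C@@H](O)[C@H](O)[C@H](O)C1 | starting material
2 | quinide acetonide (carboxyl lactonised onto 3-OH; 4,5-O-isopropylidene; 1-OH free) | O[C@]1(C(=O)O2)C[C@@H]2[C@@H]3OC(C)(C)O[C@@H]3C1 | intermediate
3 | reduced triol, 1-(hydroxymethyl)-4,5-(isopropylidenedioxy)cyclohexane-1,3-diol (ring configurations as in 2) | O[C@]1(CO)C[C@@H](O)[C@@H]2OC(C)(C)O[C@@H]2C1 | intermediate
4 | (3R,4S,5R)-3-hydroxy-4,5-(isopropylidenedioxy)cyclohexan-1-one | O=C1C[C@@H](O)[C@@H]2OC(C)(C)O[C@@H]2C1 | intermediate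
5 | 3-O-methanesulfonate of 4 (configuration unchanged) | O=C1C[C@@H](OS(C)(=O)=O)[C@@H]2OC(C)(C)O[C@@H]2C1 | intermediate
6 | (4S,5R)-4,5-(isopropylidenedioxy)cyclohex-2-en-1-one | O=C1C=C[C@@H]2OC(C)(C)O[C@@H]2C1 | intermediate
7 | (1R,4S,5R)-4,5-(isopropylidenedioxy)-1-vinylcyclohex-2-en-1-ol | O[C@]1(C=C)C=C[C@@H]2OC(C)(C)O[C@@H]2C1 | intermediate
8 | (1R,2R,3R,4R,5R)-2,3-epoxy-4,5-(isopropylidenedioxy)-1-vinylcyclohexan-1-ol | O[C@]1(C=C)[C@@H]2O[C@@H]2[C@@H]3OC(C)(C)O[C@@H]3C1 | intermediate
9 | (1R,2R,3R,4R,5R)-2,3-epoxy-1-vinylcyclohexane-1,4,5-triol | O[C@]1(C=C)[C@@H]2O[C@@H]2[C@H](O)[C@H](O)C1 | intermediate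
10 | (4S,5R,6S)-5,6-epoxy-2,4-dihydroxy-4-vinylcyclohex-2-en-1-one | OC1=C[C@@](O)(C=C)[C@@H]2O[C@@H]2C1=O | intermediate
11 | (4S,5R,6S)-5,6-epoxy-4-hydroxy-1-oxo-4-vinylcyclohex-2-en-2-yl trifluoromethanesulfonate | FC(F)(F)S(=O)(=O)OC1=C[C@@](O)(C=C)[C@@H]2O[C@@H]2C1=O | intermediate
12 | (S)-3-bromo-2-methylpropan-1-ol | C[C@@H](CO)CBr | starting material
13 | (R)-2-methylhexan-1-ol | CCCC[C@@H](C)CO | intermediate
14 | (R)-2-methylhexanal | CCCC[C@@H](C)C=O | intermediate
15 | (2E,4R)-2,4-dimethyloct-2-enal | CCCC[C@@H](C)/C=C(C)/C=O | intermediate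
16 | (2E,4E,6R)-4,6-dimethyldeca-2,4-dienamide | CCCC[C@@H](C)/C=C(C)/C=C/C(N)=O | intermediate
17 | (2E,4E,6R)-N-[(4S,5R,6S)-5,6-epoxy-4-hydroxy-1-oxo-4-vinylcyclohex-2-en-2-yl]-4,6-dimethyldeca-2,4-dienamide | CCCC[C@@H](C)/C=C(C)/C=C/C(=O)NC1=C[C@@](O)(C=C)[C@@H]2O[C@@H]2C1=O | intermediate
18 | ethyl (2E)-4-oxobut-2-enoate | CCOC(=O)/C=C/C=O | starting material
19 | ethyl (2E,4E)-5-iodopenta-2,4-dienoate | CCOC(=O)/C=C/C=C/I | intermediate
20 | (2E,4E)-5-iodopenta-2,4-dienoic acid | OC(=O)/C=C/C=C/I | intermediate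
21 | 2-amino-3-hydroxycyclopent-2-en-1-one hydrochloride | NC1=C(O)CCC1=O.Cl | starting material
22 | (2E,4E)-5-iodopenta-2,4-dienoyl chloride | ClC(=O)/C=C/C=C/I | intermediate
23 | (2E,4E)-N-(2-hydroxy-5-oxocyclopent-1-en-1-yl)-5-iodopenta-2,4-dienamide | O=C(/C=C/C=C/I)NC1=C(O)CCC1=O | intermediate
24 | CNP0262080.2, (2E,4E,6R)-N-[(4S,5R,6S)-5,6-epoxy-4-hydroxy-4-[(1E,3E,5E)-7-[(2-hydroxy-5-oxocyclopent-1-en-1-yl)amino]-7-oxohepta-1,3,5-trienyl]-1-oxocyclohex-2-en-2-yl]-4,6-dimethyldeca-2,4-dienamide | CCCC[C@@H](C)/C=C(C)/C=C/C(=O)NC1=C[C@@](O)(/C=C/C=C/C=C/C(=O)NC2=C(O)CCC2=O)[C@@H]2O[C@@H]2C1=O | target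

**Step count and risks**

Total: 16 steps. Longest linear sequence: 10 steps (steps 1–8, 12 and 16). Each side-chain branch takes 3 steps.

The three steps most likely to fail, in route order:

The double oxidation of step 7 may over-oxidise, or the diosphenol may dehydrate and aromatise. The fallback sets out from triol 9 and oxidises one hydroxyl at a time. Mono-oxidation through the dibutylstannylene acetal (Bu2SnO, MeOH, reflux; then NBS, CHCl3, 23 °C) gives the α-hydroxy ketone (2R,4R,5R,6S)-5,6-epoxy-2,4-dihydroxy-4-vinylcyclohexan-1-one F1. Oxidation of this ketol with Cu(OAc)2 in aqueous AcOH at 60 °C comes back to the route at diosphenol 10.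

The new photochemical C–N coupling of step 12 may fail because nickel or the reduced photocatalyst attacks the α,β-epoxy ketone, or because the amidate does not bind or does not eliminate. The fallback uses known chemistry, sets out from triflate 11 (with amide 16) and comes back at enamide 17 in one operation. It is the thermal palladium-catalysed amidation of the enol triflate (Pd2(dba)3, Xantphos, Cs2CO3, 1,4-dioxane, 50 °C), a two-electron cross-coupling between zerovalent and divalent palladium that needs neither light nor nickel. New compounds on its way: none F0.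

The Heck coupling of step 16 is run on a base- and heat-sensitive epoxyquinol with an acidic coupling partner. The fallback sets out from enamide 17. Cross-metathesis with pinacol vinylboronate (second-generation Hoveyda–Grubbs catalyst, CH2Cl2, 40 °C) gives the alkenyl boronate (2E,4E,6R)-N-[(4S,5R,6S)-5,6-epoxy-4-hydroxy-1-oxo-4-[(E)-2-(4,4,5,5-tetramethyl-1,3,2-dioxaborolan-2-yl)vinyl]cyclohex-2-en-2-yl]-4,6-dimethyldeca-2,4-dienamide F2. Suzuki–Miyaura coupling of F2 with iodide 23 (Pd(PPh3)4, K3PO4, THF/H2O, 23 °C) comes back to the route at target 24.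

**Further compounds**

F1 | step 7 | (2R,4R,5R,6S)-5,6-epoxy-2,4-dihydroxy-4-vinylcyclohexan-1-one | O[C@]1(C=C)[C@@H]2O[C@@H]2C(=O)[C@H](O)C1
F0 | step 12 | none | none
F2 | step 16 | (2E,4E,6R)-N-[(4S,5R,6S)-5,6-epoxy-4-hydroxy-1-oxo-4-[(E)-2-(4,4,5,5-tetramethyl-1,3,2-dioxaborolan-2-yl)vinyl]cyclohex-2-en-2-yl]-4,6-dimethyldeca-2,4-dienamide | CCCC[C@@H](C)/C=C(C)/C=C/C(=O)NC1=C[C@@](O)(/C=C/B3OC(C)(C)C(C)(C)O3)[C@@H]2O[C@@H]2C1=O
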